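The plan cuts the pyranone ring F of the flavonol at its carbonyl carbon and at the O1–C2 bond. Ring F is attached to carbon E1 of the pyrogallol ring E, next to E2, which bears the bulky flavan C4; this crowding is turned to advantage by carrying only a linear ethynyl group on E1. A single palladium-catalysed operation then unites that alkyne, carbon monoxide and 5-(benzyloxy)-2-iodophenol, making both C–C bonds of the new carbonyl and the O1–C2 bond, so that ring F is assembled on the open side of ring E. The precursor is the perbenzylated (2R,3S,4S)-4-(2-ethynylaryl)flavan, reached by aryl addition to an enantioenriched flavanone, dehydration and hydroboration.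

Key step: step 12

Remarks on the chemistry:
- Ring labels: in the flavan unit, ring A is the benzo ring, ring C the pyran ring and ring B the catechol ring. Ring E is the pyrogallol ring; E1 is its carbon bonded to C2 of the chromone and E2 its carbon bonded to flavan C4. In the chromone, ring D is the benzo ring and ring F the pyranone.
- Assumption: the sense of induction in step 2 is taken from the behaviour of cyclic enones with the same catalyst, so the (R)-configured PyOX ligand is expected to give the 2S flavanone; the antipodal ligand serves if the opposite sense is found.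
- The target is all-trans in ring C (C2 aryl, C3 oxygen and C4 aryl alternate faces), which is what anti-selective syn hydroboration of the 2S flav-3-ene should deliver.

Step 1
Reactants: 1 7-hydroxy-4H-chromen-4-one
Product: 2 7-(benzyloxy)-4H-chromen-4-one
Conditions: BnBr, K2CO3, acetone, reflux
Reagents that add atoms: benzyl bromide, BrCc1ccccc1
Why: Williamson etherification of the acidic 7-OH with a weak carbonate base is routine and should leave the base-sensitive pyranone intact.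

Step 2
Reactants: 2 7-(benzyloxy)-4H-chromen-4-one; 3 [3,4-bis(benzyloxy)phenyl]boronic acid
Product: 4 (2S)-7-(benzyloxy)-2-[3,4-bis(benzyloxy)phenyl]chroman-4-one
Conditions: Pd(OCOCF3)2 (5 mol %), (R)-t-BuPyOX (6 mol %), NH4PF6 (30 mol %), H2O (5 equiv), ClCH2CH2Cl, 60 °C
Reagents that add atoms: none
Why: Palladium-catalysed asymmetric conjugate addition of an arylboronic acid to a chromone, in which the cationic arylpalladium–PyOX complex transfers the aryl group to C2 under ligand control and the palladium enolate is protonated under non-basic conditions, so the new C2 centre should not racemise by retro-oxa-Michael opening.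

Step 3
Reactants: 5 3,4,5-trihydroxybenzaldehyde
Product: 6 3,4,5-tris(benzyloxy)benzaldehyde
Conditions: BnBr (3.6 equiv), K2CO3, DMF, 60 °C, N2
Reagents that add atoms: benzyl bromide, BrCc1ccccc1
Why: Threefold Williamson etherification of the pyrogallol hydroxyls under inert gas is standard and the non-enolisable aldehyde is a spectator.

Step 4
Reactants: 6 3,4,5-tris(benzyloxy)benzaldehyde
Product: 7 2-bromo-3,4,5-tris(benzyloxy)benzaldehyde
Conditions: NBS (1.05 equiv), MeCN, rt → 50 °C, dark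
Reagents that add atoms: N-bromosuccinimide, BrN1C(=O)CCC1=O
Why: Electrophilic aromatic bromination at one of the two equivalent free positions, each activated by an ortho and a para benzyloxy group, should stop at the monobromide because the aldehyde and the first bromine deactivate the ring.

Step 5
Reactants: 7 2-bromo-3,4,5-tris(benzyloxy)benzaldehyde
Product: 8 2-[2-bromo-3,4,5-tris(benzyloxy)phenyl]-1,3-dioxolane
Conditions: HOCH2CH2OH, p-TsOH (cat.), toluene, reflux, Dean–Stark
Reagents that add atoms: ethane-1,2-diol, OCCO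
Why: Acid-catalysed acetalisation with azeotropic removal of water masks the aldehyde against the organometallic and borane steps that follow.

Step 6
Reactants: 8 2-[2-bromo-3,4,5-tris(benzyloxy)phenyl]-1,3-dioxolane; 4 (2S)-7-(benzyloxy)-2-[3,4-bis(benzyloxy)phenyl]chroman-4-one
Product: 11 (2S)-7-(benzyloxy)-2-[3,4-bis(benzyloxy)phenyl]-4-[2,3,4-tris(benzyloxy)-6-(1,3-dioxolan-2-yl)phenyl]chroman-4-ol, via aryllithium 9 (not isolated), via arylcerium dichloride 10 (not isolated)
Conditions: 8 (1.5 equiv), n-BuLi, THF, −78 °C; CeCl3 (anhydrous), −78 °C; then 4, −78 → −30 °C; aq. NH4Cl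
Reagents that add atoms: none
Why: Bromine–lithium exchange followed by transmetalation gives a weakly basic organocerium reagent that should add to the enolisable ketone in a 1,2-fashion without triggering enolate-driven opening of ring C; the new C4 carbinol centre forms as an epimer mixture that is erased in step 7.

Step 7
Reactants: 11 (2S)-7-(benzyloxy)-2-[3,4-bis(benzyloxy)phenyl]-4-[2,3,4-tris(benzyloxy)-6-(1,3-dioxolan-2-yl)phenyl]chroman-4-ol
Product: 12 (2S)-7-(benzyloxy)-2-[3,4-bis(benzyloxy)phenyl]-4-[2,3,4-tris(benzyloxy)-6-(1,3-dioxolan-2-yl)phenyl]-2H-chromene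
Conditions: MsCl, Et3N, DMAP (cat.), CH2Cl2, 0 °C → rt, dark
Reagents that add atoms: none
Why: Dehydration through the tertiary mesylate, whose ionisation is assisted by the para-benzyloxy group and the ortho ring oxygen of ring A, can only remove a C3 hydrogen and so should give the single flav-3-ene under non-acidic conditions that spare the acetal; C2 is untouched, and cold, dark handling avoids electrocyclic opening of the 2H-chromene.

Step 8
Reactants: 12 (2S)-7-(benzyloxy)-2-[3,4-bis(benzyloxy)phenyl]-4-[2,3,4-tris(benzyloxy)-6-(1,3-dioxolan-2-yl)phenyl]-2H-chromene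
Product: 14 (2R,3S,4S)-7-(benzyloxy)-2-[3,4-bis(benzyloxy)phenyl]-4-[2,3,4-tris(benzyloxy)-6-(1,3-dioxolan-2-yl)phenyl]chroman-3-ol, via C3 alkylborane 13 (not isolated)
Conditions: BH3·SMe2, THF, 0 °C → rt, dark; then 3 M NaOH, 30 % H2O2, 0 °C → rt
Reagents that add atoms: hydrogen peroxide, OO
Why: Hydroboration–oxidation places boron on C3 (away from the diaryl-substituted C4) from the face opposite the C2 aryl group, the syn-delivered hydrogen pushes the ring E aryl at C4 to the other face, and oxidation with retention should give the 2,3-trans-3,4-trans alcohol, setting C3 and C4 under control of C2.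

Step 9
Reactants: 14 (2R,3S,4S)-7-(benzyloxy)-2-[3,4-bis(benzyloxy)phenyl]-4-[2,3,4-tris(benzyloxy)-6-(1,3-dioxolan-2-yl)phenyl]chroman-3-ol
Product: 16 2-[(2R,3S,4S)-3,7-bis(benzyloxy)-2-[3,4-bis(benzyloxy)phenyl]chroman-4-yl]-3,4,5-tris(benzyloxy)benzaldehyde, via 3-O-benzyl dioxolane 15 (not isolated)
Conditions: NaH, BnBr, n-Bu4NI (cat.), DMF, 0 °C → rt; then 2 M aq. HCl, THF, rt (same flask)
Reagents that add atoms: benzyl bromide, BrCc1ccccc1; water, O
Why: Williamson benzylation of the secondary alkoxide followed by acid-catalysed acetal hydrolysis, in this order so that the free 3-OH cannot close a six-membered lactol onto the liberated aldehyde; the mild acid should not affect the benzylated C4 diarylmethine.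

Step 10
Reactants: 16 2-[(2R,3S,4S)-3,7-bis(benzyloxy)-2-[3,4-bis(benzyloxy)phenyl]chroman-4-yl]-3,4,5-tris(benzyloxy)benzaldehyde
Product: 17 (2R,3S,4S)-3,7-bis(benzyloxy)-2-[3,4-bis(benzyloxy)phenyl]-4-[2,3,4-tris(benzyloxy)-6-ethynylphenyl]chromane
Conditions: dimethyl (1-diazo-2-oxopropyl)phosphonate, K2CO3, MeOH/THF (1:1), 0 °C → rt
Reagents that add atoms: dimethyl (1-diazo-2-oxopropyl)phosphonate, CC(=O)C(=[N+]=[N-])P(=O)(OC)OC
Why: Ohira–Bestmann (Seyferth–Gilbert) homologation converts the non-enolisable aryl aldehyde into the terminal alkyne under mild carbonate conditions that do not touch the stereocentres.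

Step 11
Reactants: 18 3-(benzyloxy)phenol
Product: 19 5-(benzyloxy)-2-iodophenol
Conditions: I2, NaHCO3, THF/H2O (1:1), 0 °C → rt
Reagents that add atoms: iodine, II
Why: Electrophilic iodination under bicarbonate conditions should take the less hindered ortho position of the phenol, which is also para to the benzyloxy group.

Step 12
Reactants: 17 (2R,3S,4S)-3,7-bis(benzyloxy)-2-[3,4-bis(benzyloxy)phenyl]-4-[2,3,4-tris(benzyloxy)-6-ethynylphenyl]chromane; 19 5-(benzyloxy)-2-iodophenol
Product: 22 7-(benzyloxy)-2-{3,4,5-tris(benzyloxy)-2-[(2R,3S,4S)-3,7-bis(benzyloxy)-2-[3,4-bis(benzyloxy)phenyl]chroman-4-yl]phenyl}-4H-chromen-4-one, via ynone 20 (not isolated), via enaminone 21 (not isolated)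
Conditions: PdCl2(PPh3)2 (5 mol %), CO (20 bar), Et2NH/toluene (1:1), 110 °C, autoclave; 19 (1.5 equiv)
Reagents that add atoms: carbon monoxide, [C-]#[O+]
Why: Zerovalent palladium, formed in situ from PdCl2(PPh3)2, inserts into the C–I bond of 19, CO insertion gives an aroylpalladium species, and the amine-deprotonated alkyne of 17 is transferred and reductively eliminated as ynone 20, which creates both C–C bonds of the ring F carbonyl. Diethylamine then adds to the β-carbon of 20 to give enaminone 21, and the neighbouring phenol displaces the amine by addition–elimination, forming O1–C2 and closing ring F in the 6-endo sense. The closest known reaction type is the carbonylative Sonogashira annulation of 2-iodophenols with terminal arylacetylenes to flavones in secondary amines. No stereocentre is created, and the near-neutral medium should leave the C2, C3 and C4 centres of ring C and all benzyl ethers untouched. The step needs flavone (6-endo) rather than aurone (5-exo) closure, which the amine relay through 21 and the Michael polarity of the ynone secure, and carbonylation rather than direct alkyne–aryl coupling, which the CO pressure and the absence of copper secure. Because all intermolecular bond formation occurs at the terminal alkyne carbon, two atoms away from E1, the flavan on E2 does not obstruct it.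

Step 13
Reactants: 22 7-(benzyloxy)-2-{3,4,5-tris(benzyloxy)-2-[(2R,3S,4S)-3,7-bis(benzyloxy)-2-[3,4-bis(benzyloxy)phenyl]chroman-4-yl]phenyl}-4H-chromen-4-one
Product: 25 7-(benzyloxy)-3-hydroxy-2-{3,4,5-tris(benzyloxy)-2-[(2R,3S,4S)-3,7-bis(benzyloxy)-2-[3,4-bis(benzyloxy)phenyl]chroman-4-yl]phenyl}-4H-chromen-4-one, via 3-lithioflavone 23 (not isolated), via dimethyl boronate 24 (not isolated)
Conditions: LiN(i-Pr)2 (2.2 equiv), THF, −78 °C; B(OMe)3, −78 → 0 °C; AcOH, 30 % H2O2, 0 °C → rt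
Reagents that add atoms: hydrogen peroxide, OO
Why: Carbonyl-assisted lithiation of the flavone at C3, borylation and peroxide oxidation of the C–B bond is the established lithiation–borylation–oxidation route from flavones to flavonols, and at −78 °C the amide base should not metalate the benzyl ethers or the ring C positions.

Step 14
Reactants: 25 7-(benzyloxy)-3-hydroxy-2-{3,4,5-tris(benzyloxy)-2-[(2R,3S,4S)-3,7-bis(benzyloxy)-2-[3,4-bis(benzyloxy)phenyl]chroman-4-yl]phenyl}-4H-chromen-4-one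
Product: 26 2-{2-[(2R,3S,4S)-2-(3,4-dihydroxyphenyl)-3,7-dihydroxychroman-4-yl]-3,4,5-trihydroxyphenyl}-3,7-dihydroxy-4H-chromen-4-one
Conditions: H2 (1 atm), Pd(OH)2/C, THF/MeOH (1:1), rt; filtration and concentration under argon
Reagents that add atoms: none
Why: Hydrogenolysis of all eight benzyl ethers over Pd(OH)2/C at ambient pressure is standard for perbenzylated flavonoids and should spare the pyranone double bond and the benzylic C–O and C–C bonds of ring C, so the three stereocentres persist.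

Compound list
1 | 7-hydroxy-4H-chromen-4-one | O=c1ccoc2cc(O)ccc12 | starting material
2 | 7-(benzyloxy)-4H-chromen-4-one | O=c1ccoc2cc(OCc5ccccc5)ccc12 | intermediate
3 | [3,4-bis(benzyloxy)phenyl]boronic acid | OB(O)c1ccc(OCc5ccccc5)c(OCc5ccccc5)c1 | starting material
4 | (2S)-7-(benzyloxy)-2-[3,4-bis(benzyloxy)phenyl]chroman-4-one | O=C1C[C@@H](c2ccc(OCc5ccccc5)c(OCc5ccccc5)c2)Oc2cc(OCc5ccccc5)ccc12 | intermediate
5 | 3,4,5-trihydroxybenzaldehyde | O=Cc1cc(O)c(O)c(O)c1 | starting material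
6 | 3,4,5-tris(benzyloxy)benzaldehyde | O=Cc1cc(OCc5ccccc5)c(OCc5ccccc5)c(OCc5ccccc5)c1 | intermediate
7 | 2-bromo-3,4,5-tris(benzyloxy)benzaldehyde | O=Cc1cc(OCc5ccccc5)c(OCc5ccccc5)c(OCc5ccccc5)c1Br | intermediate
8 | 2-[2-bromo-3,4,5-tris(benzyloxy)phenyl]-1,3-dioxolane | Brc1c(C2OCCO2)cc(OCc5ccccc5)c(OCc5ccccc5)c1OCc5ccccc5 | intermediate
9 | [2,3,4-tris(benzyloxy)-6-(1,3-dioxolan-2-yl)phenyl]lithium | [Li]c1c(C2OCCO2)cc(OCc5ccccc5)c(OCc5ccccc5)c1OCc5ccccc5 | intermediate (not isolated)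
10 | dichloro[2,3,4-tris(benzyloxy)-6-(1,3-dioxolan-2-yl)phenyl]cerium | Cl[Ce](Cl)c1c(C2OCCO2)cc(OCc5ccccc5)c(OCc5ccccc5)c1OCc5ccccc5 | intermediate (not isolated)
11 | (2S)-7-(benzyloxy)-2-[3,4-bis(benzyloxy)phenyl]-4-[2,3,4-tris(benzyloxy)-6-(1,3-dioxolan-2-yl)phenyl]chroman-4-ol (both C4 epimers) | OC1(c2c(C3OCCO3)cc(OCc5ccccc5)c(OCc5ccccc5)c2OCc5ccccc5)C[C@@H](c2ccc(OCc5ccccc5)c(OCc5ccccc5)c2)Oc2cc(OCc5ccccc5)ccc12 | intermediate
12 | (2S)-7-(benzyloxy)-2-[3,4-bis(benzyloxy)phenyl]-4-[2,3,4-tris(benzyloxy)-6-(1,3-dioxolan-2-yl)phenyl]-2H-chromene | C1(c2c(C3OCCO3)cc(OCc5ccccc5)c(OCc5ccccc5)c2OCc5ccccc5)=C[C@@H](c2ccc(OCc5ccccc5)c(OCc5ccccc5)c2)Oc2cc(OCc5ccccc5)ccc12 | intermediate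
13 | C3 borane adduct of 12 (BH2 on C3 anti to the C2 aryl, hydrogen on C4 syn to boron) | O1CCOC1c1cc(OCc5ccccc5)c(OCc5ccccc5)c(OCc5ccccc5)c1[C@@H]2c3ccc(OCc5ccccc5)cc3O[C@H](c4ccc(OCc5ccccc5)c(OCc5ccccc5)c4)[C@H]2B | intermediate (not isolated)
14 | (2R,3S,4S)-7-(benzyloxy)-2-[3,4-bis(benzyloxy)phenyl]-4-[2,3,4-tris(benzyloxy)-6-(1,3-dioxolan-2-yl)phenyl]chroman-3-ol | O1CCOC1c1cc(OCc5ccccc5)c(OCc5ccccc5)c(OCc5ccccc5)c1[C@@H]2c3ccc(OCc5ccccc5)cc3O[C@H](c4ccc(OCc5ccccc5)c(OCc5ccccc5)c4)[C@H]2O | intermediate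
15 | 2-{2-[(2R,3S,4S)-3,7-bis(benzyloxy)-2-[3,4-bis(benzyloxy)phenyl]chroman-4-yl]-3,4,5-tris(benzyloxy)phenyl}-1,3-dioxolane | O1CCOC1c1cc(OCc5ccccc5)c(OCc5ccccc5)c(OCc5ccccc5)c1[C@@H]2c3ccc(OCc5ccccc5)cc3O[C@H](c4ccc(OCc5ccccc5)c(OCc5ccccc5)c4)[C@H]2OCc5ccccc5 | intermediate (not isolated)
16 | 2-[(2R,3S,4S)-3,7-bis(benzyloxy)-2-[3,4-bis(benzyloxy)phenyl]chroman-4-yl]-3,4,5-tris(benzyloxy)benzaldehyde | O=Cc1cc(OCc5ccccc5)c(OCc5ccccc5)c(OCc5ccccc5)c1[C@@H]2c3ccc(OCc5ccccc5)cc3O[C@H](c4ccc(OCc5ccccc5)c(OCc5ccccc5)c4)[C@H]2OCc5ccccc5 | intermediate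
17 | (2R,3S,4S)-3,7-bis(benzyloxy)-2-[3,4-bis(benzyloxy)phenyl]-4-[2,3,4-tris(benzyloxy)-6-ethynylphenyl]chromane | C#Cc1cc(OCc5ccccc5)c(OCc5ccccc5)c(OCc5ccccc5)c1[C@@H]2c3ccc(OCc5ccccc5)cc3O[C@H](c4ccc(OCc5ccccc5)c(OCc5ccccc5)c4)[C@H]2OCc5ccccc5 | intermediate
18 | 3-(benzyloxy)phenol | Oc1cccc(OCc5ccccc5)c1 | starting material
19 | 5-(benzyloxy)-2-iodophenol | Oc1cc(OCc5ccccc5)ccc1I | intermediate
20 | 1-[4-(benzyloxy)-2-hydroxyphenyl]-3-{3,4,5-tris(benzyloxy)-2-[(2R,3S,4S)-3,7-bis(benzyloxy)-2-[3,4-bis(benzyloxy)phenyl]chroman-4-yl]phenyl}prop-2-yn-1-one | O=C(C#Cc1cc(OCc5ccccc5)c(OCc5ccccc5)c(OCc5ccccc5)c1[C@@H]2c3ccc(OCc5ccccc5)cc3O[C@H](c4ccc(OCc5ccccc5)c(OCc5ccccc5)c4)[C@H]2OCc5ccccc5)c6ccc(OCc5ccccc5)cc6O | intermediate (not isolated)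
21 | 1-[4-(benzyloxy)-2-hydroxyphenyl]-3-(diethylamino)-3-{3,4,5-tris(benzyloxy)-2-[(2R,3S,4S)-3,7-bis(benzyloxy)-2-[3,4-bis(benzyloxy)phenyl]chroman-4-yl]phenyl}prop-2-en-1-one (drawn E; either geometry cyclises) | O=C(/C=C(/N(CC)CC)c1cc(OCc5ccccc5)c(OCc5ccccc5)c(OCc5ccccc5)c1[C@@H]2c3ccc(OCc5ccccc5)cc3O[C@H](c4ccc(OCc5ccccc5)c(OCc5ccccc5)c4)[C@H]2OCc5ccccc5)c6ccc(OCc5ccccc5)cc6O | intermediate (not isolated)
22 | 7-(benzyloxy)-2-{3,4,5-tris(benzyloxy)-2-[(2R,3S,4S)-3,7-bis(benzyloxy)-2-[3,4-bis(benzyloxy)phenyl]chroman-4-yl]phenyl}-4H-chromen-4-one | O=c1cc(-c2cc(OCc5ccccc5)c(OCc5ccccc5)c(OCc5ccccc5)c2[C@@H]2c3ccc(OCc5ccccc5)cc3O[C@H](c3ccc(OCc5ccccc5)c(OCc5ccccc5)c3)[C@H]2OCc5ccccc5)oc2cc(OCc5ccccc5)ccc12 | intermediate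
23 | 3-lithio derivative of 22 | O=c1c([Li])c(-c2cc(OCc5ccccc5)c(OCc5ccccc5)c(OCc5ccccc5)c2[C@@H]2c3ccc(OCc5ccccc5)cc3O[C@H](c3ccc(OCc5ccccc5)c(OCc5ccccc5)c3)[C@H]2OCc5ccccc5)oc2cc(OCc5ccccc5)ccc12 | intermediate (not isolated)
24 | dimethyl boronate of 22 at chromone C3 | O=c1c(B(OC)OC)c(-c2cc(OCc5ccccc5)c(OCc5ccccc5)c(OCc5ccccc5)c2[C@@H]2c3ccc(OCc5ccccc5)cc3O[C@H](c3ccc(OCc5ccccc5)c(OCc5ccccc5)c3)[C@H]2OCc5ccccc5)oc2cc(OCc5ccccc5)ccc12 | intermediate (not isolated)
25 | 7-(benzyloxy)-3-hydroxy-2-{3,4,5-tris(benzyloxy)-2-[(2R,3S,4S)-3,7-bis(benzyloxy)-2-[3,4-bis(benzyloxy)phenyl]chroman-4-yl]phenyl}-4H-chromen-4-one | O=c1c(O)c(-c2cc(OCc5ccccc5)c(OCc5ccccc5)c(OCc5ccccc5)c2[C@@H]2c3ccc(OCc5ccccc5)cc3O[C@H](c3ccc(OCc5ccccc5)c(OCc5ccccc5)c3)[C@H]2OCc5ccccc5)oc2cc(OCc5ccccc5)ccc12 | intermediate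
26 | 2-{2-[(2R,3S,4S)-2-(3,4-dihydroxyphenyl)-3,7-dihydroxychroman-4-yl]-3,4,5-trihydroxyphenyl}-3,7-dihydroxy-4H-chromen-4-one | O=c1c(O)c(-c2cc(O)c(O)c(O)c2[C@@H]2c3ccc(O)cc3O[C@H](c3ccc(O)c(O)c3)[C@H]2O)oc2cc(O)ccc12 | target

Total step count: 14.
Longest linear sequence: 11 steps (from 5 through steps 3–10 and 12–14 to 26).

Steps most likely to fail

Step 6. The doubly ortho-substituted arylmetal may act as a base rather than a nucleophile towards the electron-rich ketone, and the resulting enolate may open ring C by β-elimination of the phenoxide, which would return racemised or ring-opened material. The fallback avoids both carbonyl addition and dehydration. It sets out from 4 and 8 and returns at 12. Treatment of 4 with Tf2O and 2,6-di-tert-butyl-4-methylpyridine in CH2Cl2 should give the enol triflate (2S)-7-(benzyloxy)-2-[3,4-bis(benzyloxy)phenyl]-2H-chromen-4-yl trifluoromethanesulfonate F1 without passing through a free enolate. Lithiation of 8 (n-BuLi, THF, −78 °C) and quenching with 2-isopropoxy-4,4,5,5-tetramethyl-1,3,2-dioxaborolane should give the pinacol boronate 2-[3,4,5-tris(benzyloxy)-2-(4,4,5,5-tetramethyl-1,3,2-dioxaborolan-2-yl)phenyl]-1,3-dioxolane F2. Suzuki–Miyaura coupling of the two (Pd(OAc)2, SPhos, K3PO4, toluene/H2O, 60 °C, dark) should deliver 12 directly.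

Step 12. Conjugate addition at the internal alkyne carbon beside the flavan may be slow, which would let 5-exo closure, amine carbonylation of the aryl iodide or non-carbonylative coupling compete. The fallback builds ring F by condensation and oxidative cyclisation instead. It sets out from 16 and returns at 25, bypassing steps 10, 12 and 13. Claisen–Schmidt condensation of 16 with commercial 1-[4-(benzyloxy)-2-hydroxyphenyl]ethan-1-one (CC(=O)c1ccc(OCc2ccccc2)cc1O; KOH, EtOH/THF, rt) should give the chalcone (E)-1-[4-(benzyloxy)-2-hydroxyphenyl]-3-{3,4,5-tris(benzyloxy)-2-[(2R,3S,4S)-3,7-bis(benzyloxy)-2-[3,4-bis(benzyloxy)phenyl]chroman-4-yl]phenyl}prop-2-en-1-one F3. Algar–Flynn–Oyamada oxidation (30 % H2O2, NaOH, MeOH/THF, 0 °C → rt) should then close ring F and install the 3-hydroxyl in one operation to give 25.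

Step 13. Deprotonation at chromone C3 may be incomplete, or the amide base may metalate benzylic ether positions, and the peroxide work-up may over-oxidise the electron-rich product. The fallback replaces the anionic sequence by electrophilic oxygen transfer. It sets out from 22 and returns at 25. Dimethyldioxirane (acetone/CH2Cl2, 0 °C → rt, limited excess to spare the benzyl ethers) should epoxidise the C2–C3 double bond to give the flavone 2,3-epoxide of 22 F4, obtained as a diastereomer mixture that is of no consequence. A catalytic amount of p-TsOH in CH2Cl2 should open the epoxide and tautomerise it to 25.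

Further compounds
F1 | step 6 | (2S)-7-(benzyloxy)-2-[3,4-bis(benzyloxy)phenyl]-2H-chromen-4-yl trifluoromethanesulfonate | FC(F)(F)S(=O)(=O)OC1=C[C@@H](c2ccc(OCc5ccccc5)c(OCc5ccccc5)c2)Oc2cc(OCc5ccccc5)ccc12
F2 | step 6 | 2-[3,4,5-tris(benzyloxy)-2-(4,4,5,5-tetramethyl-1,3,2-dioxaborolan-2-yl)phenyl]-1,3-dioxolane | CC1(C)OB(OC1(C)C)c1c(C2OCCO2)cc(OCc5ccccc5)c(OCc5ccccc5)c1OCc5ccccc5
F3 | step 12 | (E)-1-[4-(benzyloxy)-2-hydroxyphenyl]-3-{3,4,5-tris(benzyloxy)-2-[(2R,3S,4S)-3,7-bis(benzyloxy)-2-[3,4-bis(benzyloxy)phenyl]chroman-4-yl]phenyl}prop-2-en-1-one | O=C(/C=C/c1cc(OCc5ccccc5)c(OCc5ccccc5)c(OCc5ccccc5)c1[C@@H]2c3ccc(OCc5ccccc5)cc3O[C@H](c4ccc(OCc5ccccc5)c(OCc5ccccc5)c4)[C@H]2OCc5ccccc5)c6ccc(OCc5ccccc5)cc6O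
F4 | step 13 | 2,3-epoxide of 22 (6-(benzyloxy)-1a-aryl-1a,7a-dihydro-7H-oxireno[2,3-b]chromen-7-one, epoxide configuration undefined) | O=C1C2OC2(c3cc(OCc5ccccc5)c(OCc5ccccc5)c(OCc5ccccc5)c3[C@@H]4c6ccc(OCc5ccccc5)cc6O[C@H](c7ccc(OCc5ccccc5)c(OCc5ccccc5)c7)[C@H]4OCc5ccccc5)Oc2cc(OCc5ccccc5)ccc12
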